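## Analysis of the target

Numbering used throughout: C1 is the acid carbon, C2 the methyl-bearing carbon, C3–C6 the carbons of the dioxane, C7–C8 the methylene link, C9=C10 the exocyclic alkene. Ring B is C10–C11–C12–C13–C18–C19 and ring A is C13–C18, with the gem-dimethyl carbon C14 next to C13.

- The target (32) has two halves joined through C7–C8: a 1,2-dioxane carrying a propanoic acid on C3, and a 5,5-dimethyl-octahydronaphthalene attached through the exocyclic C9=C10 bond.
- All three stereocentres lie in the peroxide half: C2 (S), C3 (R) and the fully substituted C6 (S). C2 and C3 are syn. On the ring the C3 side chain and the C6 chain are trans (both equatorial in the chair, C6 methyl axial).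
- The fourth stereo-element is the Z alkene C9=C10: C8 is cis to C19. The two ring carbons on C10 (C11 and C19) differ only in their distance from C13=C18, so ordinary olefination of a ring-B ketone cannot tell them apart.
- The O–O bond does not tolerate low-valent metals, hydrides, phosphines at higher temperature or hydrogenation catalysts. C3–H and C2–H make the ring base-sensitive (Kornblum–DeLaMare cleavage, β-elimination from the ester enolate). The skipped diene C9=C10/C13=C18 migrates under acid.
- The hard part is the quaternary peroxide carbon C6 in a defined relation to C3. The established dioxane syntheses form a C–O bond at C3 or C6 in the ring-closing step and usually give mixtures there.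
- The strategy rests on C6: it bears a methyl group, an oxygen, a two-carbon chain toward C3 and a chain that can start as a vinyl group. This is the carbinol carbon of (R)-linalool (1). If the O–O bond is the bond that is made, the C6–O bond of 1 and a C3–O bond from an aldol reaction are both carried into the ring unchanged.

## Retrosynthetic reasoning

**32 to 30.** The acid is released last from methyl ester 30. A free acid would be decarboxylated by the xenon reagent of step 6 and would quench the ylide of step 15. The forward hydrolysis must be mild enough to spare the C2–H/C3–O array.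

**30 to 29.** The C7–C8 single bond is traced back to a C7=C8 double bond in diene 29, so that the two halves can be joined by carbonyl olefination. The forward step must saturate a disubstituted alkene without touching O–O, the trisubstituted C9=C10 or the tetrasubstituted C13=C18. A metal-free concerted hydrogen transfer does this.

**29 to 27 and 25.** C7=C8 is cut in a Wittig sense. C7 is the only linking carbon that can be a carbonyl group without an epimerisable or eliminable neighbour, because C6 is quaternary. The cut leaves all three stereocentres in aldehyde 27 and the alkene geometry in phosphonium salt 25. Ylide 28 has to react at its α-carbon and keep the C9=C10 geometry.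

**27 to 12.** The aldehyde comes from the vinyl group of dioxane 12 by ozonolysis. The vinyl group is that of linalool and serves as an inert placeholder for C7 while the peroxide is made.

**12 to 10 (key disconnection).** The O–O bond is cut, not a C–O bond, giving 1,4-diol 10. Both carbinol centres can then be built beforehand by reliable C–C chemistry and are only retained in the ring closure, which creates no stereocentre. The forward reaction must turn one hydroxyl into an oxygen electrophile and let the other attack it faster than oxidation or fragmentation.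

**10 to 9, 8, then 4 and 5.** The C2–C3 bond is an aldol bond. An auxiliary-controlled syn-aldol between imide 5 and aldehyde 4 sets C2 and C3 in one step (8). Methanolysis (9) and desilylation (10) follow.

**4 to 2 to 1.** The aldehyde carbon C3 is the former C6 of linalool. Oxidative cleavage of the trisubstituted alkene of silyl ether 2 gives 4, and the C6 stereocentre with its oxygen is bought with 1.

**25 to 24 to 23.** The phosphonium salt comes from allylic alcohol 23 through bromide 24. Both are substitutions at primary C8 that leave the alkene alone.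

**23 to 21.** The C8–O and C19–H bonds are disconnected together: 23 is the 1,4-adduct of H and OH across the diene C8=C9–C10=C19 of triene 21. A 1,4-addition through the s-cis diene places C8 and C19 on the same side of the new C9=C10 bond, which is the required geometry. The geometric problem becomes a regiochemical one: the ring double bond must sit on the C19 side of C10.

**21 to 19 and 20, 19 to 17.** C9–C10 is made by coupling dienyl triflate 19 with vinylstannane 20. The triflate comes from ketone 17 by enolisation toward C19, whose hydrogens are both α to the carbonyl and allylic to C13=C18.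

**17 to 15 to 13.** Ring B of 17 is a reduced anisole. Birch reduction of arene 15 keeps the fusion alkene and places the carbonyl on the carbon that bore the methoxy group, para to C13. The gem-dimethyl group comes from the ketone of tetralone 13, so the position of C10 relative to C14 is fixed by a commercial arene.

## Alternatives that were turned down

**Alternative 1:** Ring B is cut at C10–C19 and C11–C12 ([4+2]) and ring A at C13–C18.
- Forward key step: a palladium hydride catalyst (Pd2(dba)3, acetic acid, a phosphine) cycloisomerises enyne A1 to the exocyclic diene A2. Ynone A3 traps it in the same flask to give dienone A4.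
- For: two rings and three C–C bonds from acyclic material in one operation, with the fusion alkene formed automatically. For the carbocycle it is more step-economic than the seven steps to 25.
- Against: the diene termini C12 and C19 differ only through the gem-dimethyl group one atom away, so the orientation of A3 has no strong bias and regioisomers are likely. A4 is a cyclohexa-1,4-diene that aromatises easily. It carries C9 as a ketone, so the C9=C10 geometry must still be created, and the dioxane is not addressed.
- Comparison: the chosen route fixes the regiochemistry through the arene 13 and the geometry through the cis-1,4-addition of step 11. It spends its risk on the O–O bond, where the saving in steps is largest.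

**Alternative 2:** Ring B is cut at C12–C13.
- Forward key step: the terminal vinyl group of triflate A5 is hydroborated with a dialkylborane. PdCl2(dppf) and base then couple the primary borane with the ring-A enol triflate to give A6, the tert-butyldiphenylsilyl ether of alcohol 23. The trisubstituted alkene of A5 is set earlier by syn-carbocupration of an alkyne.
- For: the geometry is fixed by a stereospecific carbometalation before the ring exists and cannot drift in the ring closure. On the Z geometry this is at least as secure as step 11, and probably more so.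
- Against: A5 needs a longer sequence (carbometalation, an allylic electrophile, C-alkylation of a hindered ketone enolate, triflation next to a quaternary carbon). The coupling takes place at a tetrasubstituted, neopentyl-flanked triflate. The peroxide is again left to hydroperoxide additions with poor control of C2/C3.
- Comparison: the chosen route reaches the same alcohol (23) in five steps from a commercial tetralone and the dioxane with all three stereocentres in six steps from 1.

**Alternative 3:** Both C–O bonds of the dioxane (O–C3 and O–C6) are cut.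
- Forward key step: dye-sensitised photo-oxygenation of dienol A7. The free C7 hydroxyl directs the oxygen to one face in a [4+2] addition and gives dihydrodioxine A8.
- For: the reaction class is well established, the ring and two C–O bonds form at once, and the C3/C6 relation follows from the diene geometry. On the reliability of the ring-forming step it is clearly stronger than an O–O coupling without precedent.
- Against: A7 needs a (3E,5Z)-diene with a trisubstituted Z-alkene and two different silyl ethers. The Z terminus points the carbinol into the s-cis diene, so the ene reaction at the C6 methyl competes. After the cycloaddition the ring alkene must be reduced, the C7–C8 diol cleaved and C1 oxidised from alcohol to ester before it meets aldehyde 27.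
- Comparison: the chosen strategy takes C6 from the chiral pool with its oxygen attached, sets C2/C3 in one aldol at the correct oxidation level of C1, and closes a saturated ring directly.

Key step: step 6

Remark on the chemistry: step 15 should give both geometries of the new C7=C8 bond, which does not matter because step 16 saturates it. Ozonides 3 and 26 form as epimer mixtures at the new acetal carbon.

## Route

Step 1
Reactants: 1 (R)-linalool, (3R)-3,7-dimethylocta-1,6-dien-3-ol
Product: 2 triethyl{[(3R)-3,7-dimethylocta-1,6-dien-3-yl]oxy}silane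
Conditions: TESOTf, 2,6-lutidine, CH2Cl2, −78 → 0 °C
Reagents that add atoms: triethylsilyl trifluoromethanesulfonate, CC[Si](CC)(CC)OS(=O)(=O)C(F)(F)F
Why: Silylation of a hindered tertiary alcohol with a silyl triflate and a non-nucleophilic base. The triethylsilyl ether should survive ozonolysis, the boron aldol work-up and methoxide, and is later removed without touching the C6–O bond.

Step 2
Reactants: 2 triethyl{[(3R)-3,7-dimethylocta-1,6-dien-3-yl]oxy}silane
Product: 4 (4R)-4-methyl-4-[(triethylsilyl)oxy]hex-5-enal, via ozonide 3 (not isolated)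
Conditions: O3 (1.0 equiv), CH2Cl2, −78 °C, Sudan Red 7B end point; PPh3, −78 °C → rt
Reagents that add atoms: ozone, [O-][O+]=O
Why: Chemoselective ozonolysis. Ozone is electrophilic and should attack the trisubstituted alkene much faster than the vinyl group, which is monosubstituted, next to a quaternary carbon and deactivated by the allylic oxygen. Reduction of ozonide 3 gives the aldehyde carbon that becomes C3.

Step 3
Reactants: 5 (4S)-4-benzyl-3-propanoyl-1,3-oxazolidin-2-one; 4 (4R)-4-methyl-4-[(triethylsilyl)oxy]hex-5-enal
Product: 8 (4S)-4-benzyl-3-{(2S,3R,6R)-3-hydroxy-2,6-dimethyl-6-[(triethylsilyl)oxy]oct-7-enoyl}-1,3-oxazolidin-2-one, via boron enolate 6 (not isolated), via boron aldolate 7 (not isolated)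
Conditions: Bu2BOTf, iPr2NEt, CH2Cl2, 0 °C; 4, −78 → 0 °C; pH 7 buffer, MeOH, H2O2, 0 °C
Reagents that add atoms: none
Why: Evans syn-aldol reaction. The (Z)-boron enolate 6 reacts through a Zimmerman–Traxler chair with the auxiliary carbonyl turned away from the enolate oxygen, and the aldehyde approaches the face opposite the benzyl group. This should set C2 (S) and C3 (R) in the 2,3-syn relation; C6 is too remote to interfere.

Step 4
Reactants: 8 (4S)-4-benzyl-3-{(2S,3R,6R)-3-hydroxy-2,6-dimethyl-6-[(triethylsilyl)oxy]oct-7-enoyl}-1,3-oxazolidin-2-one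
Product: 9 methyl (2S,3R,6R)-3-hydroxy-2,6-dimethyl-6-[(triethylsilyl)oxy]oct-7-enoate
Conditions: NaOMe (1.1 equiv), MeOH/CH2Cl2, −10 → 0 °C; aq. NH4Cl
Reagents that add atoms: sodium methoxide, [Na+].[O-]C
Why: Methanolysis of the N-acyl oxazolidinone at the exocyclic carbonyl. Short reaction time at low temperature should avoid retro-aldol cleavage and epimerisation at C2.

Step 5
Reactants: 9 methyl (2S,3R,6R)-3-hydroxy-2,6-dimethyl-6-[(triethylsilyl)oxy]oct-7-enoate
Product: 10 methyl (2S,3R,6R)-3,6-dihydroxy-2,6-dimethyloct-7-enoate
Conditions: HF·pyridine, pyridine, THF, 0 °C → rt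
Reagents that add atoms: none
Why: Fluoride-driven cleavage of the Si–O bond. Buffering with pyridine should prevent ionisation of the tertiary allylic alcohol, and the C6–O bond is not involved.

Step 6
Reactants: 10 methyl (2S,3R,6R)-3,6-dihydroxy-2,6-dimethyloct-7-enoate
Product: 12 methyl (2S)-2-[(3R,6R)-6-ethenyl-6-methyl-1,2-dioxan-3-yl]propanoate, via alkoxyxenon fluoride 11 (not isolated)
Conditions: XeF2 (1.1 equiv), 2,6-di-tert-butyl-4-methylpyridine (2.5 equiv), CH2Cl2 (0.01 M), PFA flask, −78 → −20 °C
Reagents that add atoms: none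
Why: Proposed new method: XeF2 should exchange one fluoride for the less hindered secondary hydroxyl to give alkoxyxenon fluoride 11, in which O3 is bound to divalent xenon and has become an oxygen electrophile; the tertiary hydroxyl O6 should then attack O3 and expel zerovalent xenon and fluoride, which pays for the weak O–O bond. The closest known reactions are the exchange of XeF2 with O–H acids to give FXe–OR and Xe(OR)2 species, the collapse of Xe(OSO2F)2 to the peroxide S2O6F2 and xenon, and the use of alkoxyxenon fluorides as oxygen electrophiles toward alkenes; an intramolecular O–O coupling of two alcohols has not been shown. The ring closes by a 6-exo-tet substitution at oxygen (O6 as nucleophile, Xe–F as exocyclic leaving group) through a chair-like array C3–C4–C5–C6 in which the C3 side chain and the C6 vinyl group can both be equatorial. No stereocentre is created and neither C–O bond is broken, so C3 keeps the aldol configuration and C6 that of linalool. The step needs chemoselectivity: O–O closure must outrun loss of the C3 hydrogen from 11 (ketone formation), fragmentation at C6 and fluorination or oxy-fluorination of the vinyl group. The substrate helps through the proximity of the two oxygens, the electron-poor and hindered vinyl group and the absence of any other nucleophile. The conditions help through low temperature, high dilution and a hindered pyridine that removes HF, which would otherwise catalyse alkene fluorination and ionisation at C6.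

Step 7
Reactants: 13 6-methoxy-3,4-dihydronaphthalen-1(2H)-one
Product: 15 6-methoxy-1,1-dimethyl-1,2,3,4-tetrahydronaphthalene, via titanium alkoxide 14 (not isolated)
Conditions: Me2Zn, TiCl4, CH2Cl2, −30 °C → rt
Reagents that add atoms: dimethylzinc, C[Zn]C
Why: Geminal dimethylation of an aryl ketone with Me2TiCl2 made in the flask. Addition of the first methyl gives alkoxide 14, which ionises to a benzylic cation stabilised by the para-methoxy group and takes up the second methyl, installing the quaternary C14 next to the future fusion carbon C13.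

Step 8
Reactants: 15 6-methoxy-1,1-dimethyl-1,2,3,4-tetrahydronaphthalene
Product: 17 5,5-dimethyl-3,4,5,6,7,8-hexahydronaphthalen-2(1H)-one, via enol ether 16 (not isolated)
Conditions: Li, NH3, THF, t-BuOH, −78 → −33 °C; oxalic acid, MeOH/H2O, rt
Reagents that add atoms: water, O
Why: Birch reduction of the anisole ring gives the 2,5-dihydroanisole 16 and keeps the tetrasubstituted fusion alkene C13=C18. Mild hydrolysis with oxalic acid should give the β,γ-unsaturated ketone without conjugation, with the carbonyl at C10 as dictated by the arene.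

Step 9
Reactants: 17 5,5-dimethyl-3,4,5,6,7,8-hexahydronaphthalen-2(1H)-one
Product: 19 5,5-dimethyl-3,4,5,6,7,8-hexahydronaphthalen-2-yl trifluoromethanesulfonate, via lithium dienolate 18 (not isolated)
Conditions: LiN(SiMe3)2, THF, −78 °C; PhNTf2, −78 → 0 °C
Reagents that add atoms: N-phenylbis(trifluoromethanesulfonimide), O=S(=O)(N(c1ccccc1)S(=O)(=O)C(F)(F)F)C(F)(F)F
Why: Kinetic enolisation followed by O-sulfonylation. The C19 hydrogens are α to the carbonyl and allylic to C13=C18 and should be removed far faster than those on C11, giving the linear dienolate 18 and a triflate with the C10=C19 bond on the C19 side. This regiochemistry is later converted into alkene geometry.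

Step 10
Reactants: 19 5,5-dimethyl-3,4,5,6,7,8-hexahydronaphthalen-2-yl trifluoromethanesulfonate; 20 tributyl(ethenyl)stannane
Product: 21 2-ethenyl-5,5-dimethyl-3,4,5,6,7,8-hexahydronaphthalene
Conditions: Pd(PPh3)4 (3 mol %), LiCl, THF, 60 °C
Reagents that add atoms: none
Why: Stille coupling of an enol triflate with a vinylstannane in the presence of LiCl forms the C9–C10 bond. The triene is air- and dimerisation-sensitive and is used at once.

Step 11
Reactants: 21 2-ethenyl-5,5-dimethyl-3,4,5,6,7,8-hexahydronaphthalene
Product: 23 (2Z)-2-(5,5-dimethyl-3,4,5,6,7,8-hexahydronaphthalen-2(1H)-ylidene)ethan-1-ol, via allylboronate 22 (not isolated)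
Conditions: Ni(cod)2 (5 mol %), PCy3 (5 mol %), pinacolborane, toluene, rt; NaOH, H2O2, THF/H2O, 0 °C
Reagents that add atoms: hydrogen peroxide, OO
Why: Nickel-catalysed 1,4-hydroboration of a 1,3-diene. The diene C8=C9–C10=C19 binds zerovalent nickel in its s-cis form, boron goes to the terminal C8 and hydrogen to C19, so C8 and C19 end up cis on the new C9=C10 bond (Z). The fully substituted ends of the ring diene (C10 and C13) should not compete, and oxidation of 22 gives the alcohol without allylic shift.

Step 12
Reactants: 23 (2Z)-2-(5,5-dimethyl-3,4,5,6,7,8-hexahydronaphthalen-2(1H)-ylidene)ethan-1-ol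
Product: 24 (2Z)-2-(2-bromoethylidene)-5,5-dimethyl-1,2,3,4,5,6,7,8-octahydronaphthalene
Conditions: CBr4, PPh3, CH2Cl2, −20 → 0 °C
Reagents that add atoms: carbon tetrabromide, BrC(Br)(Br)Br
Why: Appel bromination by substitution at the primary carbon under neutral conditions, which should avoid the allyl cation and so keep the alkene geometry.

Step 13
Reactants: 24 (2Z)-2-(2-bromoethylidene)-5,5-dimethyl-1,2,3,4,5,6,7,8-octahydronaphthalene
Product: 25 [(2Z)-2-(5,5-dimethyl-3,4,5,6,7,8-hexahydronaphthalen-2(1H)-ylidene)ethyl](triphenyl)phosphonium bromide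
Conditions: PPh3, MeCN, rt, dark
Reagents that add atoms: triphenylphosphine, c1ccc(cc1)P(c1ccccc1)c1ccccc1
Why: SN2 quaternisation at the primary allylic carbon. Attack at the tertiary C10 (SN2') is sterically disfavoured.

Step 14
Reactants: 12 methyl (2S)-2-[(3R,6R)-6-ethenyl-6-methyl-1,2-dioxan-3-yl]propanoate
Product: 27 methyl (2S)-2-[(3R,6R)-6-formyl-6-methyl-1,2-dioxan-3-yl]propanoate, via ozonide 26 (not isolated)
Conditions: O3, CH2Cl2, −78 °C; Me2S, −78 °C → rt
Reagents that add atoms: ozone, [O-][O+]=O
Why: Ozonolysis of the terminal alkene; dialkyl peroxides are inert to ozone. Me2S is used for the reduction because phosphines can attack the O–O bond, and the aldehyde has no α-hydrogen and cannot epimerise.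

Step 15
Reactants: 25 [(2Z)-2-(5,5-dimethyl-3,4,5,6,7,8-hexahydronaphthalen-2(1H)-ylidene)ethyl](triphenyl)phosphonium bromide; 27 methyl (2S)-2-[(3R,6R)-6-formyl-6-methyl-1,2-dioxan-3-yl]propanoate
Product: 29 methyl (2S)-2-[(3R,6R)-6-{(3Z)-3-(5,5-dimethyl-3,4,5,6,7,8-hexahydronaphthalen-2(1H)-ylidene)prop-1-en-1-yl}-6-methyl-1,2-dioxan-3-yl]propanoate (1E/1Z mixture), via ylide 28 (not isolated)
Conditions: NaN(SiMe3)2 (0.95 equiv to 25), THF, −78 °C; 27, −78 → 0 °C
Reagents that add atoms: none
Why: Wittig reaction of a semi-stabilised allylic ylide with a non-enolisable aldehyde. The ylide should react at its α-carbon (C8) because C10 is fully substituted, and at low temperature the C9=C10 geometry should be kept. A slight deficit of base leaves no strong base to attack the ester or the ring.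

Step 16
Reactants: 29 methyl (2S)-2-[(3R,6R)-6-{(3Z)-3-(5,5-dimethyl-3,4,5,6,7,8-hexahydronaphthalen-2(1H)-ylidene)prop-1-en-1-yl}-6-methyl-1,2-dioxan-3-yl]propanoate
Product: 30 methyl (2S)-2-[(3R,6S)-6-{(3Z)-3-(5,5-dimethyl-3,4,5,6,7,8-hexahydronaphthalen-2(1H)-ylidene)propyl}-6-methyl-1,2-dioxan-3-yl]propanoate
Conditions: KO2CN=NCO2K, AcOH, MeOH/CH2Cl2, 0 °C → rt, portionwise, monitored
Reagents that add atoms: none
Why: Diimide reduction, a concerted syn transfer of two hydrogens without metal or hydride, so the O–O bond should survive. The rate falls steeply with alkene substitution, so the disubstituted C7=C8 bond of the diene should be reduced ahead of C9=C10 and C13=C18, and the reaction is stopped when 29 is consumed. The C6 descriptor changes from R to S only because C7 loses priority.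

Step 17
Reactants: 30 methyl (2S)-2-[(3R,6S)-6-{(3Z)-3-(5,5-dimethyl-3,4,5,6,7,8-hexahydronaphthalen-2(1H)-ylidene)propyl}-6-methyl-1,2-dioxan-3-yl]propanoate
Product: 32 (2S)-2-[(3R,6S)-6-{(3Z)-3-(5,5-dimethyl-3,4,5,6,7,8-hexahydronaphthalen-2(1H)-ylidene)propyl}-6-methyl-1,2-dioxan-3-yl]propanoic acid, via lithium carboxylate 31 (not isolated)
Conditions: LiOH, THF/H2O, 0 °C; 1 M HCl to pH 3
Reagents that add atoms: lithium hydroxide, [Li+].[OH-]
Why: Saponification by acyl substitution at 0 °C. The carboxylate formed protects C2–H against further deprotonation, and cold acidification should leave the skipped diene in place.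

## Compound list

1 | (R)-linalool, (3R)-3,7-dimethylocta-1,6-dien-3-ol | CC(C)=CCC[C@](C)(C=C)O | starting material
2 | triethyl{[(3R)-3,7-dimethylocta-1,6-dien-3-yl]oxy}silane | CC(C)=CCC[C@](C)(C=C)O[Si](CC)(CC)CC | intermediate
3 | 3,3-dimethyl-5-{(3R)-3-methyl-3-[(triethylsilyl)oxy]pent-4-en-1-yl}-1,2,4-trioxolane (ozonide, epimers) | CC1(C)OOC(CC[C@](C)(C=C)O[Si](CC)(CC)CC)O1 | intermediate
4 | (4R)-4-methyl-4-[(triethylsilyl)oxy]hex-5-enal | O=CCC[C@](C)(C=C)O[Si](CC)(CC)CC | intermediate
5 | (4S)-4-benzyl-3-propanoyl-1,3-oxazolidin-2-one | CCC(=O)N1[C@@H](Cc2ccccc2)COC1=O | starting material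
6 | dibutylboron (Z)-enolate of 5 | C/C=C(\OB(CCCC)CCCC)N1[C@@H](Cc2ccccc2)COC1=O | intermediate
7 | dibutylboron aldolate of 8 | C[C@H](C(=O)N1[C@@H](Cc2ccccc2)COC1=O)[C@H](OB(CCCC)CCCC)CC[C@](C)(C=C)O[Si](CC)(CC)CC | intermediate
8 | (4S)-4-benzyl-3-{(2S,3R,6R)-3-hydroxy-2,6-dimethyl-6-[(triethylsilyl)oxy]oct-7-enoyl}-1,3-oxazolidin-2-one | C[C@H](C(=O)N1[C@@H](Cc2ccccc2)COC1=O)[C@H](O)CC[C@](C)(C=C)O[Si](CC)(CC)CC | intermediate
9 | methyl (2S,3R,6R)-3-hydroxy-2,6-dimethyl-6-[(triethylsilyl)oxy]oct-7-enoate | C[C@H](C(=O)OC)[C@H](O)CC[C@](C)(C=C)O[Si](CC)(CC)CC | intermediate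
10 | methyl (2S,3R,6R)-3,6-dihydroxy-2,6-dimethyloct-7-enoate | C[C@H](C(=O)OC)[C@H](O)CC[C@](C)(C=C)O | intermediate
11 | alkoxyxenon fluoride of 10 (F–Xe–O on C3) | C[C@H](C(=O)OC)[C@H](O[Xe]F)CC[C@](C)(C=C)O | intermediate
12 | methyl (2S)-2-[(3R,6R)-6-ethenyl-6-methyl-1,2-dioxan-3-yl]propanoate | C[C@H](C(=O)OC)[C@H]1CC[C@](C)(C=C)OO1 | intermediate
13 | 6-methoxy-3,4-dihydronaphthalen-1(2H)-one | COc1ccc2c(c1)CCCC2=O | starting material
14 | dichloro(methyl)titanium alkoxide of 6-methoxy-1-methyl-1,2,3,4-tetrahydronaphthalen-1-ol | COc1ccc2c(c1)CCCC2(C)O[Ti](C)(Cl)Cl | intermediate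
15 | 6-methoxy-1,1-dimethyl-1,2,3,4-tetrahydronaphthalene | COc1ccc2c(c1)CCCC2(C)C | intermediate
16 | 6-methoxy-1,1-dimethyl-1,2,3,4,5,8-hexahydronaphthalene | COC1=CCC2=C(C1)CCCC2(C)C | intermediate
17 | 5,5-dimethyl-3,4,5,6,7,8-hexahydronaphthalen-2(1H)-one | O=C1CCC2=C(C1)CCCC2(C)C | intermediate
18 | lithium 5,5-dimethyl-3,4,5,6,7,8-hexahydronaphthalen-2-olate | [Li]OC1=CC2=C(CC1)C(C)(C)CCC2 | intermediate
19 | 5,5-dimethyl-3,4,5,6,7,8-hexahydronaphthalen-2-yl trifluoromethanesulfonate | O=S(=O)(OC1=CC2=C(CC1)C(C)(C)CCC2)C(F)(F)F | intermediate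
20 | tributyl(ethenyl)stannane | C=C[Sn](CCCC)(CCCC)CCCC | starting material
21 | 2-ethenyl-5,5-dimethyl-3,4,5,6,7,8-hexahydronaphthalene | C=CC1=CC2=C(CC1)C(C)(C)CCC2 | intermediate
22 | 2-[(2Z)-2-(5,5-dimethyl-3,4,5,6,7,8-hexahydronaphthalen-2(1H)-ylidene)ethyl]-4,4,5,5-tetramethyl-1,3,2-dioxaborolane | CC1(C)OB(C/C=C2/CCC3=C(CCCC3(C)C)C2)OC1(C)C | intermediate
23 | (2Z)-2-(5,5-dimethyl-3,4,5,6,7,8-hexahydronaphthalen-2(1H)-ylidene)ethan-1-ol | OC/C=C1/CCC2=C(CCCC2(C)C)C1 | intermediate
24 | (2Z)-2-(2-bromoethylidene)-5,5-dimethyl-1,2,3,4,5,6,7,8-octahydronaphthalene | BrC/C=C1/CCC2=C(CCCC2(C)C)C1 | intermediate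
25 | [(2Z)-2-(5,5-dimethyl-3,4,5,6,7,8-hexahydronaphthalen-2(1H)-ylidene)ethyl](triphenyl)phosphonium bromide | [Br-].c1ccc(cc1)[P+](c1ccccc1)(c1ccccc1)C/C=C1/CCC2=C(CCCC2(C)C)C1 | intermediate
26 | methyl (2S)-2-[(3R,6R)-6-methyl-6-(1,2,4-trioxolan-3-yl)-1,2-dioxan-3-yl]propanoate (ozonide, epimers) | C[C@H](C(=O)OC)[C@H]1CC[C@](C)(C2OCOO2)OO1 | intermediate
27 | methyl (2S)-2-[(3R,6R)-6-formyl-6-methyl-1,2-dioxan-3-yl]propanoate | C[C@H](C(=O)OC)[C@H]1CC[C@](C)(C=O)OO1 | intermediate
28 | [(2Z)-2-(5,5-dimethyl-3,4,5,6,7,8-hexahydronaphthalen-2(1H)-ylidene)ethylidene](triphenyl)-λ5-phosphane | c1ccc(cc1)P(c1ccccc1)(c1ccccc1)=C/C=C1/CCC2=C(CCCC2(C)C)C1 | intermediate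
29 | methyl (2S)-2-[(3R,6R)-6-{(3Z)-3-(5,5-dimethyl-3,4,5,6,7,8-hexahydronaphthalen-2(1H)-ylidene)prop-1-en-1-yl}-6-methyl-1,2-dioxan-3-yl]propanoate (1E/1Z mixture, C7=C8 left undefined) | C[C@H](C(=O)OC)[C@H]1CC[C@](C)(C=C/C=C2/CCC3=C(CCCC3(C)C)C2)OO1 | intermediate
30 | methyl (2S)-2-[(3R,6S)-6-{(3Z)-3-(5,5-dimethyl-3,4,5,6,7,8-hexahydronaphthalen-2(1H)-ylidene)propyl}-6-methyl-1,2-dioxan-3-yl]propanoate | C[C@H](C(=O)OC)[C@H]1CC[C@](C)(CC/C=C2/CCC3=C(CCCC3(C)C)C2)OO1 | intermediate
31 | lithium (2S)-2-[(3R,6S)-6-{(3Z)-3-(5,5-dimethyl-3,4,5,6,7,8-hexahydronaphthalen-2(1H)-ylidene)propyl}-6-methyl-1,2-dioxan-3-yl]propanoate | C[C@H](C(=O)[O-])[C@H]1CC[C@](C)(CC/C=C2/CCC3=C(CCCC3(C)C)C2)OO1.[Li+] | intermediate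
32 | (2S)-2-[(3R,6S)-6-{(3Z)-3-(5,5-dimethyl-3,4,5,6,7,8-hexahydronaphthalen-2(1H)-ylidene)propyl}-6-methyl-1,2-dioxan-3-yl]propanoic acid | C[C@H](C(=O)O)[C@H]1CC[C@](C)(CC/C=C2/CCC3=C(CCCC3(C)C)C2)OO1 | target

## Step count and least certain steps

Total: 17 steps. Longest linear sequence: 10 steps, either from 1 (steps 1–6, 14–17) or from 13 (steps 7–13, 15–17).

**Step 6 (key step).**
- What may go wrong: the alkoxyxenon intermediate may lose the C3 hydrogen and oxidise the carbinol to the ketone. The Xe–O bond may break homolytically, giving alkoxy radicals that fragment at C6 or abstract hydrogen. Residual HF may promote fluorination of the vinyl group or ionisation at C6 with ether formation. All of these are unimolecular or acid-catalysed paths that compete with a ring closure never shown before.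
- First recourse within the approach: move the activation to silicon (silyl ethers of 10 in place of free hydroxyls), so that a fluorosilane is released and no HF.
- Fallback with known chemistry: it sets out from aldehyde 4 and returns at aldehyde 27. It gives up the linalool C–O bond.
  - Wittig reaction of 4 with methyl 2-(triphenylphosphoranylidene)propanoate should give methyl (2E,6R)-2,6-dimethyl-6-[(triethylsilyl)oxy]octa-2,7-dienoate F1.
  - HF·pyridine gives the tertiary alcohol methyl (2E,6R)-6-hydroxy-2,6-dimethylocta-2,7-dienoate F2.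
  - Ph3SiOReO3-catalysed 1,3-transposition gives the primary allylic alcohol methyl (2E,6E)-8-hydroxy-2,6-dimethylocta-2,6-dienoate F3, separated from its (6Z) isomer F4.
  - Sharpless asymmetric epoxidation (Ti(OiPr)4, L-(+)-diethyl tartrate, t-BuOOH) sets C6 anew in methyl (2E)-5-[(2S,3S)-3-(hydroxymethyl)-2-methyloxiran-2-yl]-2-methylpent-2-enoate F5.
  - Perhydrolysis with ethereal H2O2 and catalytic H3PMo12O40 opens the epoxide at the tertiary carbon with inversion to methyl (2E,6R,7S)-6-hydroperoxy-7,8-dihydroxy-2,6-dimethyloct-2-enoate F6.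
  - Et2NH in CF3CH2OH closes the ring by conjugate addition of the hydroperoxide to the enoate, giving methyl (2S)-2-{(3R,6R)-6-[(1S)-1,2-dihydroxyethyl]-6-methyl-1,2-dioxan-3-yl}propanoate F7. C2 and C3 are not controlled here, so F7 must be separated from its C2/C3 stereoisomers F8.
  - NaIO4 cleaves the diol of F7 to aldehyde 27.

**Step 11.**
- What may go wrong: loss of site selectivity, with nickel engaging the ring diene or adding 1,2 across the vinyl group. The substrate is a conjugated triene, not a simple diene.
- Fallback: it sets out from ketone 17 and returns at alcohol 23. Horner–Wadsworth–Emmons reaction with triethyl phosphonoacetate and NaH gives ethyl (2Z)-(5,5-dimethyl-3,4,5,6,7,8-hexahydronaphthalen-2(1H)-ylidene)acetate F9 together with its E isomer F10, without selectivity. F9 is separated on AgNO3-impregnated silica and reduced with iBu2AlH to 23.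

**Step 9.**
- What may go wrong: deprotonation on the C11 side, giving the cross-conjugated triflate, or proton transfer that moves the ring alkene into conjugation. Either would put the ring double bond on the wrong side of C10 and invert or erase the geometry set in step 11.
- Fallback: it sets out from ketone 17 and returns at triene 21. Addition of vinylmagnesium bromide with CeCl3 gives 2-ethenyl-5,5-dimethyl-1,2,3,4,5,6,7,8-octahydronaphthalen-2-ol F11. Dehydration with the Burgess reagent should remove a C19 hydrogen, which is allylic and leads to the fully conjugated triene 21.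

**Step 15.**
- What may go wrong: fragmentation of the α-peroxy aldehyde (attack at the carbonyl, then C6–C7 cleavage with O–O heterolysis), or drift of the C9=C10 geometry in the delocalised ylide.
- Fallback: it sets out from alcohol 23 and returns at diene 29. Mitsunobu reaction of 23 with 1-phenyl-1H-tetrazole-5-thiol gives 5-{[(2Z)-2-(5,5-dimethyl-3,4,5,6,7,8-hexahydronaphthalen-2(1H)-ylidene)ethyl]sulfanyl}-1-phenyl-1H-tetrazole F12. Oxidation with H2O2 and (NH4)6Mo7O24 gives the sulfone 5-{[(2Z)-2-(5,5-dimethyl-3,4,5,6,7,8-hexahydronaphthalen-2(1H)-ylidene)ethyl]sulfonyl}-1-phenyl-1H-tetrazole F13. Its potassium salt (KN(SiMe3)2, −78 °C) reacts with 27 in a Julia–Kocienski olefination to give 29.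

**Step 17.**
- What may go wrong: β-elimination of the peroxide oxygen from the ester enolate (ring opening), or epimerisation at C2 under hydroxide.
- Fallback: it sets out from ester 30 and returns at acid 32. Hydrolysis with pig liver esterase in pH 7 phosphate buffer with a little acetone replaces hydroxide by a neutral acyl-transfer catalyst and makes no new compound.

## Further compounds

F1 | step 6 | methyl (2E,6R)-2,6-dimethyl-6-[(triethylsilyl)oxy]octa-2,7-dienoate | COC(=O)/C(C)=C/CC[C@](C)(C=C)O[Si](CC)(CC)CC
F2 | step 6 | methyl (2E,6R)-6-hydroxy-2,6-dimethylocta-2,7-dienoate | COC(=O)/C(C)=C/CC[C@](C)(C=C)O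
F3 | step 6 | methyl (2E,6E)-8-hydroxy-2,6-dimethylocta-2,6-dienoate | COC(=O)/C(C)=C/CC/C(C)=C/CO
F4 | step 6 | methyl (2E,6Z)-8-hydroxy-2,6-dimethylocta-2,6-dienoate | COC(=O)/C(C)=C/CC/C(C)=C\CO
F5 | step 6 | methyl (2E)-5-[(2S,3S)-3-(hydroxymethyl)-2-methyloxiran-2-yl]-2-methylpent-2-enoate | COC(=O)/C(C)=C/CC[C@]1(C)O[C@H]1CO
F6 | step 6 | methyl (2E,6R,7S)-6-hydroperoxy-7,8-dihydroxy-2,6-dimethyloct-2-enoate | COC(=O)/C(C)=C/CC[C@@](C)(OO)[C@@H](O)CO
F7 | step 6 | methyl (2S)-2-{(3R,6R)-6-[(1S)-1,2-dihydroxyethyl]-6-methyl-1,2-dioxan-3-yl}propanoate | C[C@H](C(=O)OC)[C@H]1CC[C@](C)([C@@H](O)CO)OO1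
F8 | step 6 | C2/C3 stereoisomers of F7 (mixture, C2 and C3 left undefined) | CC(C(=O)OC)C1CC[C@](C)([C@@H](O)CO)OO1
F9 | step 11 | ethyl (2Z)-(5,5-dimethyl-3,4,5,6,7,8-hexahydronaphthalen-2(1H)-ylidene)acetate | CCOC(=O)/C=C1/CCC2=C(CCCC2(C)C)C1
F10 | step 11 | ethyl (2E)-(5,5-dimethyl-3,4,5,6,7,8-hexahydronaphthalen-2(1H)-ylidene)acetate | CCOC(=O)/C=C1\CCC2=C(CCCC2(C)C)C1
F11 | step 9 | 2-ethenyl-5,5-dimethyl-1,2,3,4,5,6,7,8-octahydronaphthalen-2-ol (racemic) | C=CC1(O)CCC2=C(C1)CCCC2(C)C
F12 | step 15 | 5-{[(2Z)-2-(5,5-dimethyl-3,4,5,6,7,8-hexahydronaphthalen-2(1H)-ylidene)ethyl]sulfanyl}-1-phenyl-1H-tetrazole | c1ccc(cc1)-n1nnnc1SC/C=C1/CCC2=C(CCCC2(C)C)C1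
F13 | step 15 | 5-{[(2Z)-2-(5,5-dimethyl-3,4,5,6,7,8-hexahydronaphthalen-2(1H)-ylidene)ethyl]sulfonyl}-1-phenyl-1H-tetrazole | c1ccc(cc1)-n1nnnc1S(=O)(=O)C/C=C1/CCC2=C(CCCC2(C)C)C1
F0 | step 17 | none | none
A1 | alternative 1 | 3,3-dimethyloct-7-en-1-yne | C#CC(C)(C)CCCC=C
A2 | alternative 1 | 3,3-dimethyl-1,2-dimethylidenecyclohexane | C=C1CCCC(C)(C)C1=C
A3 | alternative 1 | 1-[(tert-butyldimethylsilyl)oxy]but-3-yn-2-one | C#CC(=O)CO[Si](C)(C)C(C)(C)C
A4 | alternative 1 | 2-[(tert-butyldimethylsilyl)oxy]-1-(5,5-dimethyl-1,4,5,6,7,8-hexahydronaphthalen-2-yl)ethan-1-one | CC1(C)CCCC2=C1CC=C(C(=O)CO[Si](C)(C)C(C)(C)C)C2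
A5 | alternative 2 | 2-[(2E)-4-{[tert-butyl(diphenyl)silyl]oxy}-2-ethenylbut-2-en-1-yl]-6,6-dimethylcyclohex-1-en-1-yl trifluoromethanesulfonate | CC1(C)CCCC(C/C(C=C)=C\CO[Si](c2ccccc2)(c2ccccc2)C(C)(C)C)=C1OS(=O)(=O)C(F)(F)F
A6 | alternative 2 | tert-butyl{[(2Z)-2-(5,5-dimethyl-3,4,5,6,7,8-hexahydronaphthalen-2(1H)-ylidene)ethyl]oxy}diphenylsilane | CC1(C)CCCC2=C1CC/C(=C/CO[Si](c3ccccc3)(c3ccccc3)C(C)(C)C)C2
A7 | alternative 3 | (3E,5Z)-2,6-dimethylocta-3,5-diene with C2 and C7 configured as in A8, tert-butyldiphenylsilyl ether on C1, free hydroxyl on C7, tert-butyldimethylsilyl ether on C8 (target numbering) | C[C@H](CO[Si](c1ccccc1)(c1ccccc1)C(C)(C)C)/C=C/C=C(/C)[C@H](O)CO[Si](C)(C)C(C)(C)C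
A8 | alternative 3 | 3,6-dihydro-1,2-dioxine with C2, C3 and C6 as in the target, tert-butyldiphenylsilyl ether on C1, free hydroxyl on C7, tert-butyldimethylsilyl ether on C8 (target numbering) | C[C@H](CO[Si](c1ccccc1)(c1ccccc1)C(C)(C)C)[C@H]1C=C[C@](C)([C@H](O)CO[Si](C)(C)C(C)(C)C)OO1
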